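**Retrosynthetic overview**

1. Enabling feature: the 3(2H)-furanone ring (O–C1=C2–C3(=O)–C4, germacrane numbering) is the cycloisomer of an α′-hydroxy ynone, and its oxygen bridges C1 and C4 of the ten-membered carbocycle C1–C10. Joining the acyl carbon C3 of a C4-hydroxy thioester to the terminal alkyne carbon C2 therefore closes the carbocycle, and the C4 hydroxyl then reaches C1 across the ring to close the furanone.
2. Disconnections (retro order): C8 and C13 esters; C5=C6 enol-lactone alkene ⇒ C6 lactol ⇒ furan (C6, C7, C11, C12, O), used as a butenolide surrogate with an sp3 C5, so that no acyclic ylidene-butenolide geometry has to be made or kept; C2–C3 and O–C1 (key cascade) ⇒ open-chain 2,3,4-trisubstituted furan 23.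
3. Fragment level: C5–C6 ⇒ 2-furyl metal + methyl (S)-2-methylglycidate (brings C4); C10 ⇒ rhodium-catalysed conjugate alkynylation; C8 ⇒ CBS reduction; furan core ⇒ furan-3,4-diyldimethanol.
4. Ring order: furan (purchased) → ten-membered carbocycle and furanone together (step 14) → butenolide from the furan with singlet oxygen (step 15) → C5=C6 inside the bridged bicycle by dehydration (step 16), so the ring dictates its geometry.

Key step: step 14

Remark on the chemistry: TBS = tert-butyldimethylsilyl, TIPS = triisopropylsilyl, TES = triethylsilyl; germacrane atom labels (C1–C15; C14 = methyl on C10, C15 = methyl on C4) are used for all intermediates; the target is (4S,5E,8S,10S).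
Assumption: (R)-DTBM-SEGPHOS is taken to give the 3S adduct in step 6; if the sense of induction proves opposite, the (S)-ligand is used without other change.

**Route**

Step 1
Reactants: 1 furan-3,4-diyldimethanol
Product: 3 mono-TBS ether of the diol, via monosodium alkoxide 2 (not isolated)
Conditions: NaH (1.0 equiv), THF, 0 → 23 °C; TBSCl (1.0 equiv), 23 °C
Reagents that add atoms: tert-butyldimethylsilyl chloride, CC(C)(C)[Si](C)(C)Cl
Why: One equivalent of NaH should convert the symmetric diol into its sparingly soluble monosodium alkoxide, whose O-silylation (silyl ether formation) gives the mono-protected diol.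

Step 2
Reactants: 3 mono-TBS ether
Product: 4 4-(TBSOCH2)furan-3-carbaldehyde
Conditions: MnO2 (activated, excess), CH2Cl2, 23 °C
Reagents that add atoms: none
Why: MnO2 oxidation of the furylic (benzylic-type) primary alcohol should stop cleanly at the aldehyde and leaves the silyl ether untouched.

Step 3
Reactants: 4 4-(TBSOCH2)furan-3-carbaldehyde
Product: 8 2-bromo-4-(TBSOCH2)furan-3-carbaldehyde, via lithium α-amino alkoxide 5 (not isolated), via C2-lithiated α-amino alkoxide 6 (not isolated), via C2-bromo α-amino alkoxide 7 (not isolated)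
Conditions: LiN(Me)CH2CH2NMe2 (from the diamine and n-BuLi), THF, −78 °C; n-BuLi (3 equiv), −20 °C; BrCCl2CCl2Br, −78 → 0 °C; H2O
Reagents that add atoms: 1,2-dibromo-1,1,2,2-tetrachloroethane, BrC(Cl)(Cl)C(Cl)(Cl)Br
Why: Directed ortho-lithiation through an in situ α-amino alkoxide: the chelating diamine arm of 5 should steer n-BuLi to C2 (the future C6) and away from C5, which is also shielded by the silyloxymethyl group, and brominative quench followed by aqueous collapse of the aminal returns the aldehyde.

Step 4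
Reactants: 8 2-bromo-4-(TBSOCH2)furan-3-carbaldehyde
Product: 9 racemic homoallylic alcohol
Conditions: allylMgBr (1.2 equiv), THF, −78 °C; aq NH4Cl
Reagents that add atoms: allylmagnesium bromide, C=CC[Mg]Br
Why: Grignard 1,2-addition to the aldehyde at −78 °C should outrun bromine–magnesium exchange, and the racemic carbinol centre created here is erased by the oxidation in step 5.

Step 5
Reactants: 9 racemic homoallylic alcohol
Product: 11 (E)-furyl propenyl ketone, via β,γ-enone 10 (not isolated)
Conditions: Dess–Martin periodinane, NaHCO3, CH2Cl2, 0 → 23 °C; filtration; DBU (0.2 equiv), CH2Cl2, 23 °C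
Reagents that add atoms: none
Why: Dess–Martin oxidation followed by amidine-mediated β,γ to α,β alkene isomerisation should deliver the conjugated enone under thermodynamic control and hence as the E isomer.

Step 6
Reactants: 11 (E)-furyl propenyl ketone
Product: 12 (3S)-β-alkynyl ketone
Conditions: [Rh(OAc)(C2H4)2]2 (2.5 mol%), (R)-DTBM-SEGPHOS (6 mol%), HC≡C–TIPS (2 equiv), 1,4-dioxane, 80 °C
Reagents that add atoms: ethynyltriisopropylsilane, C#C[Si](C(C)C)(C(C)C)C(C)C
Why: Rhodium-catalysed asymmetric conjugate alkynylation of a linear (E)-enone, in which the alkynyl group on monovalent rhodium is transferred to one enone face selected by the chiral bisphosphine (C10 set as S by catalyst control) while the bulky silyl group suppresses alkyne dimerisation.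

Step 7
Reactants: 12 (3S)-β-alkynyl ketone
Product: 13 (1S,3S)-alcohol
Conditions: (R)-Me-CBS (20 mol%), BH3·SMe2 (1.0 equiv), THF, −30 °C; MeOH
Reagents that add atoms: none
Why: Corey–Bakshi–Shibata reduction, in which the (R)-oxazaborolidine places the disubstituted furyl group as the large substituent and delivers hydride to give the (S)-carbinol at C8 by reagent control, independent of C10.

Step 8
Reactants: 13 (1S,3S)-alcohol
Product: 14 (1S,3S)-bis-silyl ether bromofuran
Conditions: TBSOTf, 2,6-lutidine, CH2Cl2, −78 → 0 °C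
Reagents that add atoms: tert-butyldimethylsilyl trifluoromethanesulfonate, CC(C)(C)[Si](C)(C)OS(=O)(=O)C(F)(F)F
Why: Silylation of the hindered secondary alcohol with the silyl triflate and a non-nucleophilic base is a standard protection that blocks O8 from competing in step 14.

Step 9
Reactants: 15 (R)-2-methylglycidol
Product: 16 (S)-2-methylglycidic acid
Conditions: RuCl3·xH2O (2 mol%), NaIO4 (3 equiv), MeCN/EtOAc/H2O, 0 → 23 °C
Reagents that add atoms: water, O (NaIO4, [Na+].[O-]I(=O)(=O)=O, is the terminal oxidant)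
Why: RuO4-type oxidation (catalytic RuCl3 with NaIO4) of the primary alcohol to the carboxylic acid is established for glycidols, and the quaternary epoxide carbon cannot epimerise (the descriptor changes from R to S only because the priorities change).

Step 10
Reactants: 16 (S)-2-methylglycidic acid
Product: 17 methyl (S)-2-methylglycidate
Conditions: TMSCHN2, MeOH/toluene, 0 °C
Reagents that add atoms: (trimethylsilyl)diazomethane, C[Si](C)(C)C=[N+]=[N-]
Why: Methyl ester formation with (trimethylsilyl)diazomethane proceeds under neutral conditions that should leave the acid-sensitive epoxide intact.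

Step 11
Reactants: 14 (1S,3S)-bis-silyl ether bromofuran; 17 methyl (S)-2-methylglycidate
Product: 20 (2S)-α-hydroxy methyl ester with TIPS-alkyne, via furyllithium 18 (not isolated), via furylmagnesium bromide 19 (not isolated)
Conditions: 14, t-BuLi (2.05 equiv), THF, −78 °C; MgBr2·OEt2, −78 → −40 °C; CuI (15 mol%), 17 (1.5 equiv), −40 → 0 °C; aq NH4Cl
Reagents that add atoms: none
Why: Bromine–lithium exchange (at −78 °C and without HMPA so that a 1,4 O-to-C silyl shift is avoided), transmetalation to magnesium and copper-catalysed SN2 opening of the glycidic ester at its unsubstituted CH2 is the known route from aryl Grignard reagents to α-hydroxy esters and leaves the C4 stereocentre of 17 untouched (S).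

Step 12
Reactants: 20 (2S)-α-hydroxy methyl ester with TIPS-alkyne
Product: 22 (2S)-α-hydroxy methyl ester with terminal alkyne, via silver acetylide 21 (not isolated)
Conditions: AgF (1.5 equiv), MeOH/THF, 23 °C, dark; then 1 M HCl
Reagents that add atoms: none
Why: Silver fluoride-mediated protodesilylation of the silylalkyne via the silver acetylide should free the terminal alkyne while the alkyl silyl ethers and the ester survive.

Step 13
Reactants: 22 (2S)-α-hydroxy methyl ester with terminal alkyne
Product: 23 S-ethyl (2S)-α-hydroxy thioester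
Conditions: AlMe3 (4 equiv), EtSH (4.4 equiv), CH2Cl2, 0 → 23 °C; cold 1 M HCl
Reagents that add atoms: ethanethiol, CCS
Why: Aluminium thiolate transesterification (Me2AlSEt generated in situ) converts the methyl ester into the thioester, the tertiary hydroxyl being carried as its aluminium alkoxide and released on work-up.

Step 14
Reactants: 23 S-ethyl (2S)-α-hydroxy thioester
Product: 26 macrocyclic furan-fused furanone, via cyclic hydroxy ynone 24 (not isolated), via diethylamino enone 25 (not isolated)
Conditions: PdCl2(dppf) (10 mol%), P(2-furyl)3 (25 mol%), CuI (1.7 equiv), Et3N, DMF, 50 °C, degassed, 23 added over 12 h (final 2 mM); then Et2NH (5 equiv), 23 °C, same flask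
Reagents that add atoms: none
Why: Proposed new method: zerovalent palladium (formed from PdCl2(dppf)) inserts into the C3–S bond of the thioester, CuI captures the thiolate and supplies the copper acetylide of C1≡C2, and reductive elimination from the acyl(alkynyl)palladium forms C2–C3 and with it the ten-membered cyclic α′-hydroxy ynone 24; the C4 hydroxyl, which faces C1 across the ring, then forms O–C1, either by direct addition to the bent alkyne or, after the Et2NH charge, by addition–elimination on the β-diethylamino enone 25, to give the 3(2H)-furanone. The closest known reaction types are the palladium/copper-catalysed coupling of thioesters with terminal alkynes to ynones (acyl Sonogashira type), Sonogashira macrocyclisation, and the amine- or gold-promoted cycloisomerisation of α′-hydroxy ynones to 3(2H)-furanones; their merger into one macrocyclising cascade is what is new. The ten-membered carbocycle closes by a formal 10-exo-trig acyl substitution at C3 and the furanone by a transannular 5-endo-dig oxa-Michael addition. No stereocentre is created, and C4 (quaternary), C8 and C10 are carried through unchanged, base-induced propargyl–allenyl isomerisation that would endanger C10 being disfavoured by the strain of a cyclic allene. The step needs ring closure to win over oligomerisation and oxidative alkyne homocoupling, which the cis arrangement of both chains on adjacent furan carbons, slow addition to about 2 mM and exclusion of oxygen should secure, and it needs O4 to be the only nucleophile at C1, which the silyl ethers on O8 and O13 secure.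

Step 15
Reactants: 26 macrocyclic furan-fused furanone
Product: 28 C6-hydroxybutenolide, via furan endoperoxide 27 (not isolated)
Conditions: O2, visible light, tetraphenylporphyrin (1 mol%), i-Pr2NEt (2 equiv), CH2Cl2, −78 → 0 °C
Reagents that add atoms: dioxygen, O=O
Why: Furan photooxygenation: [4+2] cycloaddition of singlet oxygen to the electron-rich trisubstituted furan gives endoperoxide 27, and amine-induced Kornblum–DeLaMare fragmentation at its only bridgehead C–H (C12) should make C12 the lactone carbonyl and C6 the hemiketal carbon, whose configuration is immaterial because it is removed in step 16.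

Step 16
Reactants: 28 C6-hydroxybutenolide
Product: 30 (5E)-enol lactone bis-TBS ether, via hemiketal trifluoroacetate 29 (not isolated)
Conditions: (CF3CO)2O (1.5 equiv), pyridine, DMAP (cat.), CH2Cl2, 0 → 23 °C
Reagents that add atoms: none
Why: Trifluoroacetylation of the hemiketal hydroxyl and elimination through the acyloxy-stabilised oxocarbenium ion (enol-lactonisation of a γ-keto acid pseudo-acid) should give the C5=C6 alkene, the only regiochemistry available, with the 5E geometry (C4 cis to C7) imposed by the nine-membered oxacycle that contains it.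

Step 17
Reactants: 30 (5E)-enol lactone bis-TBS ether
Product: 31 8,13-diol
Conditions: HF·pyridine, pyridine/THF, 0 → 23 °C
Reagents that add atoms: none
Why: Fluoride-mediated cleavage of both silyl ethers under buffered HF·pyridine conditions should be tolerated by the enol lactone and the furanone.

Step 18
Reactants: 31 8,13-diol
Product: 32 13-acetate
Conditions: AcCl (1.1 equiv), 2,4,6-collidine, CH2Cl2, −78 °C
Reagents that add atoms: acetyl chloride, CC(Cl)=O
Why: Kinetically controlled acetylation with acetyl chloride and collidine at −78 °C should select the unhindered primary allylic C13 hydroxyl over the secondary C8 hydroxyl flanked by the butenolide.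

Step 19
Reactants: 33 ethyl 2-(hydroxymethyl)acrylate
Product: 34 ethyl 2-(TBSOCH2)acrylate
Conditions: TBSCl, imidazole, CH2Cl2, 0 → 23 °C
Reagents that add atoms: tert-butyldimethylsilyl chloride, CC(C)(C)[Si](C)(C)Cl
Why: Standard silyl ether formation protects the primary hydroxyl of the acrylate.

Step 20
Reactants: 34 ethyl 2-(TBSOCH2)acrylate
Product: 35 2-(TBSOCH2)acrylic acid
Conditions: LiOH·H2O, THF/H2O, 0 °C; 1 M HCl to pH 3
Reagents that add atoms: lithium hydroxide, [Li+].[OH-]
Why: Saponification of the ethyl ester with LiOH at 0 °C followed by mild acidification gives the acid with the silyl ether intact.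

Step 21
Reactants: 32 13-acetate; 35 2-(TBSOCH2)acrylic acid
Product: 37 TBS ether of the target, via mixed anhydride 36 (not isolated)
Conditions: 35, 2,4,6-trichlorobenzoyl chloride, Et3N, toluene, 23 °C; then 32, DMAP, 0 → 23 °C
Reagents that add atoms: none
Why: Yamaguchi esterification through mixed anhydride 36 acylates the hindered secondary C8 hydroxyl with retention (no bond to C8 is broken), and acetyl migration from O13 is disfavoured because the primary acetate is the more stable ester.

Step 22
Reactants: 37 TBS ether of the target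
Product: 38 CNP0193735.1
Conditions: HF·pyridine, pyridine/THF, 0 °C
Reagents that add atoms: none
Why: HF·pyridine removes the primary silyl ether without touching the two esters, the enol lactone or the furanone.

**Compound list**

1 | furan-3,4-diyldimethanol | OCc1cocc1CO | starting material
2 | sodium [4-(hydroxymethyl)furan-3-yl]methanolate | [Na]OCc1cocc1CO | intermediate (not isolated)
3 | [4-({[tert-butyl(dimethyl)silyl]oxy}methyl)furan-3-yl]methanol | OCc1cocc1CO[Si](C)(C)C(C)(C)C | intermediate
4 | 4-({[tert-butyl(dimethyl)silyl]oxy}methyl)furan-3-carbaldehyde | O=Cc1cocc1CO[Si](C)(C)C(C)(C)C | intermediate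
5 | lithium α-amino alkoxide from 4 and LiN(Me)CH2CH2NMe2 | CN(C)CCN(C)C(O[Li])c1cocc1CO[Si](C)(C)C(C)(C)C | intermediate (not isolated)
6 | 5 lithiated at furan C2 | CN(C)CCN(C)C(O[Li])c1c([Li])occ1CO[Si](C)(C)C(C)(C)C | intermediate (not isolated)
7 | 2-bromo derivative of 5 | CN(C)CCN(C)C(O[Li])c1c(Br)occ1CO[Si](C)(C)C(C)(C)C | intermediate (not isolated)
8 | 2-bromo-4-({[tert-butyl(dimethyl)silyl]oxy}methyl)furan-3-carbaldehyde | O=Cc1c(Br)occ1CO[Si](C)(C)C(C)(C)C | intermediate
9 | rac-1-[2-bromo-4-(TBSOCH2)furan-3-yl]but-3-en-1-ol | C=CCC(O)c1c(Br)occ1CO[Si](C)(C)C(C)(C)C | intermediate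
10 | 1-[2-bromo-4-(TBSOCH2)furan-3-yl]but-3-en-1-one | C=CCC(=O)c1c(Br)occ1CO[Si](C)(C)C(C)(C)C | intermediate (not isolated)
11 | (2E)-1-[2-bromo-4-(TBSOCH2)furan-3-yl]but-2-en-1-one | C/C=C/C(=O)c1c(Br)occ1CO[Si](C)(C)C(C)(C)C | intermediate
12 | (3S)-1-[2-bromo-4-(TBSOCH2)furan-3-yl]-3-methyl-5-(triisopropylsilyl)pent-4-yn-1-one | O=C(C[C@H](C)C#C[Si](C(C)C)(C(C)C)C(C)C)c1c(Br)occ1CO[Si](C)(C)C(C)(C)C | intermediate
13 | (1S,3S)-1-[2-bromo-4-(TBSOCH2)furan-3-yl]-3-methyl-5-(triisopropylsilyl)pent-4-yn-1-ol | O[C@H](c1c(Br)occ1CO[Si](C)(C)C(C)(C)C)C[C@H](C)C#C[Si](C(C)C)(C(C)C)C(C)C | intermediate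
14 | TBS ether of 13 (1S,3S) | CC(C)(C)[Si](C)(C)O[C@H](c1c(Br)occ1CO[Si](C)(C)C(C)(C)C)C[C@H](C)C#C[Si](C(C)C)(C(C)C)C(C)C | intermediate
15 | (R)-(2-methyloxiran-2-yl)methanol, (R)-2-methylglycidol | OC[C@]1(C)CO1 | starting material
16 | (S)-2-methyloxirane-2-carboxylic acid | OC(=O)[C@]1(C)CO1 | intermediate
17 | methyl (S)-2-methyloxirane-2-carboxylate | COC(=O)[C@]1(C)CO1 | intermediate
18 | 2-furyllithium from 14 | CC(C)(C)[Si](C)(C)O[C@H](c1c([Li])occ1CO[Si](C)(C)C(C)(C)C)C[C@H](C)C#C[Si](C(C)C)(C(C)C)C(C)C | intermediate (not isolated)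
19 | 2-furylmagnesium bromide from 14 | CC(C)(C)[Si](C)(C)O[C@H](c1c([Mg]Br)occ1CO[Si](C)(C)C(C)(C)C)C[C@H](C)C#C[Si](C(C)C)(C(C)C)C(C)C | intermediate (not isolated)
20 | methyl (2S)-3-{3-[(1S,3S)-1-(TBSO)-3-methyl-5-(triisopropylsilyl)pent-4-yn-1-yl]-4-(TBSOCH2)furan-2-yl}-2-hydroxy-2-methylpropanoate | CC(C)(C)[Si](C)(C)O[C@H](c1c(C[C@](C)(O)C(=O)OC)occ1CO[Si](C)(C)C(C)(C)C)C[C@H](C)C#C[Si](C(C)C)(C(C)C)C(C)C | intermediate
21 | silver acetylide of 22 | CC(C)(C)[Si](C)(C)O[C@H](c1c(C[C@](C)(O)C(=O)OC)occ1CO[Si](C)(C)C(C)(C)C)C[C@H](C)C#C[Ag] | intermediate (not isolated)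
22 | methyl (2S)-3-{3-[(1S,3S)-1-(TBSO)-3-methylpent-4-yn-1-yl]-4-(TBSOCH2)furan-2-yl}-2-hydroxy-2-methylpropanoate | CC(C)(C)[Si](C)(C)O[C@H](c1c(C[C@](C)(O)C(=O)OC)occ1CO[Si](C)(C)C(C)(C)C)C[C@H](C)C#C | intermediate
23 | S-ethyl (2S)-3-{3-[(1S,3S)-1-(TBSO)-3-methylpent-4-yn-1-yl]-4-(TBSOCH2)furan-2-yl}-2-hydroxy-2-methylpropanethioate | CC(C)(C)[Si](C)(C)O[C@H](c1c(C[C@](C)(O)C(=O)SCC)occ1CO[Si](C)(C)C(C)(C)C)C[C@H](C)C#C | intermediate
24 | (4S,8S,10S)-8,13-bis(TBSO)-4-hydroxy-6,12-epoxygermacra-6,11-dien-1-yn-3-one (ten-membered cyclic α′-hydroxy ynone; furan = C6, C7, C11, C12, O) | CC(C)(C)[Si](C)(C)O[C@H]1C[C@H](C)C#CC(=O)[C@@](C)(O)Cc2occ(CO[Si](C)(C)C(C)(C)C)c21 | intermediate (not isolated)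
25 | (4S,8S,10S)-8,13-bis(TBSO)-1-(diethylamino)-4-hydroxy-6,12-epoxygermacra-1,6,11-trien-3-one | CC(C)(C)[Si](C)(C)O[C@H]1C[C@H](C)C(N(CC)CC)=CC(=O)[C@@](C)(O)Cc2occ(CO[Si](C)(C)C(C)(C)C)c21 | intermediate (not isolated)
26 | (4S,8S,10S)-8,13-bis(TBSO)-1,4:6,12-diepoxygermacra-1,6,11-trien-3-one (furanone bridged across the carbocycle, furan fused at C6/C7) | CC(C)(C)[Si](C)(C)O[C@H]1C[C@H](C)C2=CC(=O)[C@](C)(Cc3occ(CO[Si](C)(C)C(C)(C)C)c31)O2 | intermediate
27 | 6,12-epidioxide (furan endoperoxide) of 26 | CC(C)(C)[Si](C)(C)O[C@H]1C[C@H](C)C2=CC(=O)[C@](C)(CC34OOC(O3)C(CO[Si](C)(C)C(C)(C)C)=C41)O2 | intermediate (not isolated)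
28 | (4S,8S,10S)-8,13-bis(TBSO)-1,4-epoxy-6-hydroxy-3-oxogermacra-1,7(11)-dien-12,6-olide (C6 epimers) | CC(C)(C)[Si](C)(C)O[C@H]1C[C@H](C)C2=CC(=O)[C@](C)(CC3(O)OC(=O)C(CO[Si](C)(C)C(C)(C)C)=C31)O2 | intermediate
29 | 6-O-trifluoroacetate of 28 | CC(C)(C)[Si](C)(C)O[C@H]1C[C@H](C)C2=CC(=O)[C@](C)(CC3(OC(=O)C(F)(F)F)OC(=O)C(CO[Si](C)(C)C(C)(C)C)=C31)O2 | intermediate (not isolated)
30 | (4S,5E,8S,10S)-8,13-bis(TBSO)-1,4-epoxy-3-oxogermacra-1,5,7(11)-trien-12,6-olide | CC(C)(C)[Si](C)(C)O[C@H]1C[C@H](C)C2=CC(=O)[C@](C)(/C=C3/OC(=O)C(CO[Si](C)(C)C(C)(C)C)=C31)O2 | intermediate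
31 | (4S,5E,8S,10S)-1,4-epoxy-8,13-dihydroxy-3-oxogermacra-1,5,7(11)-trien-12,6-olide | O[C@H]1C[C@H](C)C2=CC(=O)[C@](C)(/C=C3/OC(=O)C(CO)=C31)O2 | intermediate
32 | (4S,5E,8S,10S)-13-acetoxy-1,4-epoxy-8-hydroxy-3-oxogermacra-1,5,7(11)-trien-12,6-olide | O[C@H]1C[C@H](C)C2=CC(=O)[C@](C)(/C=C3/OC(=O)C(COC(C)=O)=C31)O2 | intermediate
33 | ethyl 2-(hydroxymethyl)prop-2-enoate | C=C(CO)C(=O)OCC | starting material
34 | ethyl 2-({[tert-butyl(dimethyl)silyl]oxy}methyl)prop-2-enoate | C=C(CO[Si](C)(C)C(C)(C)C)C(=O)OCC | intermediate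
35 | 2-({[tert-butyl(dimethyl)silyl]oxy}methyl)prop-2-enoic acid | C=C(CO[Si](C)(C)C(C)(C)C)C(=O)O | intermediate
36 | mixed anhydride of 35 and 2,4,6-trichlorobenzoic acid | C=C(CO[Si](C)(C)C(C)(C)C)C(=O)OC(=O)c1c(Cl)cc(Cl)cc1Cl | intermediate (not isolated)
37 | (4S,5E,8S,10S)-13-acetoxy-8-{[2-(TBSOCH2)acryloyl]oxy}-1,4-epoxy-3-oxogermacra-1,5,7(11)-trien-12,6-olide | C=C(CO[Si](C)(C)C(C)(C)C)C(=O)O[C@H]1C[C@H](C)C2=CC(=O)[C@](C)(/C=C3/OC(=O)C(COC(C)=O)=C31)O2 | intermediate
38 | CNP0193735.1, (4S,5E,8S,10S)-13-acetoxy-1,4-epoxy-8-{[2-(hydroxymethyl)acryloyl]oxy}-3-oxogermacra-1,5,7(11)-trien-12,6-olide | C=C(CO)C(=O)O[C@H]1C[C@H](C)C2=CC(=O)[C@](C)(/C=C3/OC(=O)C(COC(C)=O)=C31)O2 | target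

**Step count and risks**

Total step count: 22. Longest linear sequence: 18 steps (steps 1–8, 11–18, 21, 22); steps 9–10 and 19–20 are two-step side branches.

Steps most likely to fail:

1. Step 14 (proposed new method). Ring closure may lose to intermolecular coupling or oxidative alkyne homocoupling, the hindered acyl palladium may decarbonylate before transmetalation, or the cascade may stall at the ynone or enaminone stage. The fallback uses known chemistry, sets out from 22 and comes back at 26. Alkyne 22 is iodinated (NIS, AgNO3 cat., acetone) to the iodoalkyne ester F1. The ester is reduced (i-Bu2AlH, CH2Cl2, −78 °C) to the α-hydroxy aldehyde F2. An intramolecular Nozaki–Hiyama–Kishi reaction (CrCl2, NiCl2 cat., THF, high dilution) closes the ten-membered ring to the macrocyclic propargylic diol F3. MnO2 oxidises the propargylic alcohol to ynone 24, isolated in this variant, and (Ph3P)AuCl/AgOTf (cat.) in toluene cycloisomerises 24 to 26.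

2. Step 15. Collapse of the endoperoxide may not follow the Kornblum–DeLaMare course, or, once C6 reaches the carbonyl oxidation level, amine-induced retro-oxa-Michael opening of the furanone through C5 deprotonation may compete. The fallback sets out from 26 and comes back at 28. NBS/NaHCO3 in aqueous acetone at −20 °C opens the furan oxidatively to the (Z)-keto-enal F4. Pinnick oxidation (NaClO2, NaH2PO4, 2-methyl-2-butene, t-BuOH/H2O) of the aldehyde under buffered acidic conditions gives the cis keto acid, which closes to lactol 28.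

3. Step 11. Transfer of the hindered, doubly ortho-substituted furyl group from copper to the epoxide may be slow, so that attack at the ester carbonyl or silyl migration takes over. The fallback sets out from 14 and 15 and comes back at 20. Glycidol 15 is silylated (Et3SiCl, imidazole) to the epoxy silyl ether F5. Furyllithium 18, made from 14 as in step 11, opens F5 at its CH2 terminus with BF3·OEt2 at −78 °C to give the tertiary alcohol F6. PPTS/MeOH removes the primary TES group selectively to give the diol F7. TEMPO/PhI(OAc)2 in MeCN/H2O oxidises the primary alcohol to the α-hydroxy acid F8, and TMSCHN2 gives 20.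

**Further compounds**

F1 | step 14 | methyl (2S)-3-{3-[(1S,3S)-1-(TBSO)-5-iodo-3-methylpent-4-yn-1-yl]-4-(TBSOCH2)furan-2-yl}-2-hydroxy-2-methylpropanoate | CC(C)(C)[Si](C)(C)O[C@H](c1c(C[C@](C)(O)C(=O)OC)occ1CO[Si](C)(C)C(C)(C)C)C[C@H](C)C#CI
F2 | step 14 | (2S)-3-{3-[(1S,3S)-1-(TBSO)-5-iodo-3-methylpent-4-yn-1-yl]-4-(TBSOCH2)furan-2-yl}-2-hydroxy-2-methylpropanal | CC(C)(C)[Si](C)(C)O[C@H](c1c(C[C@](C)(O)C=O)occ1CO[Si](C)(C)C(C)(C)C)C[C@H](C)C#CI
F3 | step 14 | (4S,8S,10S)-8,13-bis(TBSO)-6,12-epoxygermacra-6,11-dien-1-yne-3,4-diol (C3 epimers) | CC(C)(C)[Si](C)(C)O[C@H]1C[C@H](C)C#CC(O)[C@@](C)(O)Cc2occ(CO[Si](C)(C)C(C)(C)C)c21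
F4 | step 15 | (4S,7Z,8S,10S)-8,13-bis(TBSO)-1,4-epoxy-3,6-dioxogermacra-1,7(11)-dien-12-al | CC(C)(C)[Si](C)(C)O[C@H]1C[C@H](C)C2=CC(=O)[C@](C)(CC(=O)/C1=C(\C=O)CO[Si](C)(C)C(C)(C)C)O2
F5 | step 11 | (S)-triethyl[(2-methyloxiran-2-yl)methoxy]silane | CC[Si](CC)(CC)OC[C@]1(C)CO1
F6 | step 11 | (2S)-1-{3-[(1S,3S)-1-(TBSO)-3-methyl-5-(triisopropylsilyl)pent-4-yn-1-yl]-4-(TBSOCH2)furan-2-yl}-2-methyl-3-[(triethylsilyl)oxy]propan-2-ol | CC(C)(C)[Si](C)(C)O[C@H](c1c(C[C@](C)(O)CO[Si](CC)(CC)CC)occ1CO[Si](C)(C)C(C)(C)C)C[C@H](C)C#C[Si](C(C)C)(C(C)C)C(C)C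
F7 | step 11 | (2S)-3-{3-[(1S,3S)-1-(TBSO)-3-methyl-5-(triisopropylsilyl)pent-4-yn-1-yl]-4-(TBSOCH2)furan-2-yl}-2-methylpropane-1,2-diol | CC(C)(C)[Si](C)(C)O[C@H](c1c(C[C@](C)(O)CO)occ1CO[Si](C)(C)C(C)(C)C)C[C@H](C)C#C[Si](C(C)C)(C(C)C)C(C)C
F8 | step 11 | (2S)-3-{3-[(1S,3S)-1-(TBSO)-3-methyl-5-(triisopropylsilyl)pent-4-yn-1-yl]-4-(TBSOCH2)furan-2-yl}-2-hydroxy-2-methylpropanoic acid | CC(C)(C)[Si](C)(C)O[C@H](c1c(C[C@](C)(O)C(=O)O)occ1CO[Si](C)(C)C(C)(C)C)C[C@H](C)C#C[Si](C(C)C)(C(C)C)C(C)C
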